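The constants were chosen freely; no experiment stands behind them.

I did it by hand.

starting material 0.050 M; gas phase 10 mM (held); free catalyst 70 µM; time 2.0 d

- at the start none of the gas is dissolved
- run time (flask): 2.0 d

    free catalyst → spent catalyst B (k1 = 3.40 × 10⁻⁶ /s)
    dissolved gas + free catalyst → spent catalyst A (k2 = 6.50 × 10⁻⁴ /M/s)
    starting material + dissolved gas + free catalyst → free catalyst + target (k3 = 4.08 /M²/s)
    dissolved gas → decomposed reagent (k4 = 3.93 × 10⁻⁶ /s)
    gas phase ⇌ dissolved gas, rate k5*(csat - [dissolved gas]) (k5 = 2.63 × 10⁻⁴ /s, csat = 10 mM)

- amount of target at 2.0 d, in percent of the starting material charged
- the change that raises the amount of target at 2.0 d, in percent of the starting material charged most ("none" if none brings more than 2 percentage points) (south-west / north / east / none)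
- amount of target at 2.0 d, in percent of the starting material charged, after north

- south-west: doubling the amount of free catalyst, all else as stated
- north: doubling the saturation concentration of gas phase, all else as stated
- east: doubling the transfer coefficient of step 5, all else as stated

You wanted a quick figure, so I took the gas transfer first. Step 5 refills the solution at 2.63 × 10⁻⁴ /s, while step 3 at the charged amounts draws the gas at 1.43 × 10⁻⁵ /s; the refill is faster than that draw, so I held c(dissolved gas) at 10 mM from the start. At that level the free catalyst dies in a pseudo-first-order way at 9.90 × 10⁻⁶ /s, the sum of steps 1 and 2, a lifetime of 28.1 h, longer than the refill time of 1.06 h. Step 3 gives its catalyst back, so it costs none.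

I carried one quantity, the reach of the catalyst: the logarithm of charged over remaining starting material, earned by the asked time per unit of catalyst charged, 3380 /M. Multiplied by the charge, it gave the logarithm for this flask, and that meant 21.0% of target.

North doubles the saturation concentration of the gas, and with it the rate of step 2, so its reach of 4680 /M is less than twice the first, and I got 28.0%. The transfer coefficient that east doubles does not enter the reach, so east gains nothing in this reckoning. My choice was south-west.

Your hunch, the forecast, said 20%, 27% after north and south-west as the best change, holding that “conversion is then limited by the catalyst dying with a lifetime of about a day”. My first figure is higher than its.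

The simulation gave 20.2%, 27.3% after north, and south-west as best, with gains of 16 percentage points for south-west, 7.1 points for north and 0.41 points for east.

A larger charge of free catalyst took the target away from the forecast's 20%. The neighbouring flask held 2.8 × 10⁻⁴ M of free catalyst, the rest as in the recipe. The reach does not contain the charge, so I multiplied the same 3380 /M by the new charge and got 61.1% of target at 2.0 d. In the simulated neighbouring flask, 42% of the starting material was left and the target stood at 58.3%.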